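**Retrosynthetic overview**
- Feature: ring A, the central resorcinol ring, carries the cinnamoyl carbonyl on C1', oxygens on C2' and C4', hydrogens on C3' and C6' and the phenol ring C on C5'. The carbonyl, C2'–O and C4'–O form a 1,3,5-tricarbonyl (triketide) array with no oxygen at C6', the pattern left by a Claisen ring closure on a cinnamoyl starter. Ring B is the 4-hydroxyphenyl ring of that cinnamoyl group and ring D is the 2,4-dihydroxyphenyl ketone ring.
- Last disconnections: the six O–Me bonds (global demethylation), then the bond from ring C to the CH= carbon of the second chalcone (Heck coupling of an aryl bromide with 2,4-dimethoxyphenyl vinyl ketone).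
- Key disconnection: ring A is taken back to its cyclohexane-1,3-dione and cut at C1'–C6' and C3'–C4' into (E)-6-(4-methoxyphenyl)hex-5-ene-2,4-dione (Michael donor and Claisen nucleophile) and methyl 2-(5-bromo-2-methoxyphenyl)acrylate (Michael acceptor and acyl donor).
- The diketone comes from acetylacetone and 4-methoxybenzaldehyde, the acrylate from (5-bromo-2-methoxyphenyl)acetic acid and formaldehyde.
- Ring order: rings B, C and D are bought as benzene rings; ring A is the only ring made, closed in step 4 and aromatised in step 5.

Key step: step 4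

Remark: boron- or metal-bound species that exist only until the aqueous work-up of their own step (chelates, enolates, alkoxides, aryl borates) and the partly methylated or demethylated stages of steps 6 and 10 are not counted as separate compounds.

**Route**

Step 1
Reactants: 1 acetylacetone (pentane-2,4-dione); 2 p-anisaldehyde (4-methoxybenzaldehyde)
Product: 3 (E)-6-(4-methoxyphenyl)hex-5-ene-2,4-dione
Conditions: 1 (3 equiv), B2O3 (2 equiv), EtOAc, 40 °C; 2 (1 equiv), B(OBu)3 (2 equiv); n-BuNH2 (0.5 equiv), 40 °C; then 0.4 M HCl, 60 °C
Reagents that add atoms: none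
Why: Boron-templated aldol condensation as used for curcuminoids, in which chelation of the enolised diketone to boron blocks Knoevenagel reaction at the central carbon and directs the amine-catalysed condensation to a terminal methyl group, the excess of 1 holds the reaction at the mono-adduct, and the E alkene results from the E1cB dehydration as the more stable isomer.

Step 2
Reactants: 4 (5-bromo-2-methoxyphenyl)acetic acid
Product: 5 methyl (5-bromo-2-methoxyphenyl)acetate
Conditions: MeOH, H2SO4 (cat.), reflux
Reagents that add atoms: methanol, CO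
Why: Fischer esterification driven by methanol as solvent, with the aryl bromide and the aryl methyl ether inert to the acid.

Step 3
Reactants: 5 methyl (5-bromo-2-methoxyphenyl)acetate
Product: 7 methyl 2-(5-bromo-2-methoxyphenyl)acrylate, via hydroxymethyl ester 6 (not isolated)
Conditions: (CH2O)n (2 equiv), K2CO3 (2 equiv), Bu4NI (0.1 equiv), toluene, 80 °C; product kept cold over BHT
Reagents that add atoms: formaldehyde (as paraformaldehyde), C=O
Why: Aldol addition of the arylacetate enolate to formaldehyde followed by E1cB dehydration under solid–liquid phase transfer, the standard α-methylenation of arylacetic esters to 2-arylacrylates, with a carbonate base too weak to start anionic polymerisation.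

Step 4
Reactants: 3 (E)-6-(4-methoxyphenyl)hex-5-ene-2,4-dione; 7 methyl 2-(5-bromo-2-methoxyphenyl)acrylate
Product: 9 annulated dione 6-(5-bromo-2-methoxyphenyl)-4-[(E)-3-(4-methoxyphenyl)prop-2-enoyl]cyclohexane-1,3-dione (tautomeric mixture; written as its bis-enol), via open-chain Michael adduct 8 (not isolated)
Conditions: 3 (1.05 equiv), KOtBu (1.05 equiv), THF, 0 °C; 7 (1.0 equiv) added slowly, 0 °C → rt; KOtBu (1.3 equiv), t-BuOH, 50 °C; then 1 M HCl
Reagents that add atoms: none
Why: The potassium enolate of 3 should add through its central carbon to the unsubstituted CH2 terminus of 7 (Michael addition, C1'–C6'), proton transfer gives the diketonate of 8, and under the second base charge the methyl ketone is enolised reversibly and attacks the ester carbonyl with loss of methoxide (intramolecular Claisen condensation, C3'–C4'). The closest known chemistry is the Michael–Claisen annulation of acetoacetates and 1,3-diketones with acrylates to 4-acylcyclohexane-1,3-diones, the same logic as the dimedone synthesis. Ring A closes by a 6-(enolendo)-exo-trig attack on the ester through an unstrained chair-like array, and immediate deprotonation of the triketone makes the closure irreversible. No stereocentre has to be controlled, because the sp3 centres C1' and C5' of 9 are epimerisable and disappear in step 5. Addition to the acrylate and not to the styryl enone is secured because that enone stays part of a diketonate throughout and carries a donor aryl group on its β-carbon, whereas 7 offers an unhindered terminus and gives an aryl-stabilised ester enolate; O-acylation to an enol lactone is reversed by alkoxide, so only the C-acylated triketone enolate accumulates. One equivalent of base in the first stage leaves no free alkoxide to oligomerise 7, and 7 is not used in excess so that the acidic C3' of the product cannot add a second acrylate.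

Step 5
Reactants: 9 annulated dione 6-(5-bromo-2-methoxyphenyl)-4-[(E)-3-(4-methoxyphenyl)prop-2-enoyl]cyclohexane-1,3-dione
Product: 10 (E)-1-[5-(5-bromo-2-methoxyphenyl)-2,4-dihydroxyphenyl]-3-(4-methoxyphenyl)prop-2-en-1-one
Conditions: DDQ (1.1 equiv), 1,4-dioxane, rt → 50 °C
Reagents that add atoms: none
Why: Quinone dehydrogenation of a cyclohexane-1,3-dione to a resorcinol, in which the bis-enol tautomer of 9 is a 1,4-cyclohexadiene whose doubly allylic C6'–H is taken as hydride by DDQ and loss of a C3' proton gives the arene, while the mild temperature should spare the anisole rings, the enone and the new 2'-hydroxychalcone.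

Step 6
Reactants: 10 (E)-1-[5-(5-bromo-2-methoxyphenyl)-2,4-dihydroxyphenyl]-3-(4-methoxyphenyl)prop-2-en-1-one
Product: 11 (E)-1-[5-(5-bromo-2-methoxyphenyl)-2,4-dimethoxyphenyl]-3-(4-methoxyphenyl)prop-2-en-1-one
Conditions: MeI (5 equiv), K2CO3 (4 equiv), DMF, rt → 40 °C
Reagents that add atoms: iodomethane, CI
Why: Williamson ether synthesis on both phenols (the chelated 2'-OH needs the excess and mild warming, and any flavanone formed by oxa-Michael closure reopens under the base and is trapped), so that no phenoxide can add to the vinyl ketone or bind palladium in step 9.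

Step 7
Reactants: 12 aldehyde 2,4-dimethoxybenzaldehyde
Product: 13 carbinol 1-(2,4-dimethoxyphenyl)prop-2-en-1-ol (racemic)
Conditions: vinylmagnesium bromide (1.2 equiv), THF, −20 → 0 °C; sat. aq. NH4Cl
Reagents that add atoms: vinylmagnesium bromide, C=C[Mg]Br
Why: Grignard 1,2-addition to the aldehyde, giving the carbinol centre as a racemate, which is of no consequence because step 8 removes it.

Step 8
Reactants: 13 carbinol 1-(2,4-dimethoxyphenyl)prop-2-en-1-ol
Product: 14 aryl vinyl ketone 1-(2,4-dimethoxyphenyl)prop-2-en-1-one
Conditions: MnO2 (activated, 10 equiv), CH2Cl2, rt; filtered, BHT added, used at once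
Reagents that add atoms: none
Why: MnO2 oxidation of an allylic and benzylic alcohol under neutral heterogeneous conditions, which should deliver the polymerisation-prone enone without exposure to acid or base.

Step 9
Reactants: 11 (E)-1-[5-(5-bromo-2-methoxyphenyl)-2,4-dimethoxyphenyl]-3-(4-methoxyphenyl)prop-2-en-1-one; 14 aryl vinyl ketone 1-(2,4-dimethoxyphenyl)prop-2-en-1-one
Product: 15 (E)-1-(2,4-dimethoxyphenyl)-3-[3-[2,4-dimethoxy-5-[(E)-3-(4-methoxyphenyl)prop-2-enoyl]phenyl]-4-methoxyphenyl]prop-2-en-1-one (hexamethyl ether of the target)
Conditions: 14 (2 equiv, in portions), Pd(OAc)2 (5 mol %), P(o-tol)3 (10 mol %), Et3N (2 equiv), BHT (cat.), DMF, 90 °C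
Reagents that add atoms: none
Why: Mizoroki–Heck reaction in which zerovalent palladium formed from Pd(OAc)2 and the phosphine inserts into the C–Br bond, syn-carbopalladation of the monosubstituted alkene of 14 places the aryl group on the terminal carbon and syn β-hydride elimination sets the E enone, while the 1,2-disubstituted chalcone alkene already present should insert far more slowly.

Step 10
Reactants: 15 hexamethyl ether of the target
Product: 16 rhuschalcone VI, (E)-1-(2,4-dihydroxyphenyl)-3-[3-[2,4-dihydroxy-5-[(E)-3-(4-hydroxyphenyl)prop-2-enoyl]phenyl]-4-hydroxyphenyl]prop-2-en-1-one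
Conditions: BBr3 (12 equiv, 1 M in CH2Cl2), CH2Cl2, −78 °C → rt; then ice-water
Reagents that add atoms: none
Why: Lewis acid ether cleavage in which BBr3 coordinates each of the six aryl methyl ethers and bromide removes the methyl group by SN2 (the ethers ortho to the carbonyl groups first, through chelation), a standard conversion of methoxychalcones into hydroxychalcones that should leave both E enones intact when the quench is kept cold to limit flavanone closure.

**Compound list**
1 | acetylacetone (pentane-2,4-dione) | CC(=O)CC(C)=O | starting material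
2 | p-anisaldehyde (4-methoxybenzaldehyde) | COc1ccc(C=O)cc1 | starting material
3 | (E)-6-(4-methoxyphenyl)hex-5-ene-2,4-dione | COc1ccc(/C=C/C(=O)CC(C)=O)cc1 | intermediate
4 | (5-bromo-2-methoxyphenyl)acetic acid | COc1ccc(Br)cc1CC(=O)O | starting material
5 | methyl (5-bromo-2-methoxyphenyl)acetate | COC(=O)Cc1cc(Br)ccc1OC | intermediate
6 | methyl 2-(5-bromo-2-methoxyphenyl)-3-hydroxypropanoate (racemic; not isolated) | COC(=O)C(CO)c1cc(Br)ccc1OC | intermediate
7 | methyl 2-(5-bromo-2-methoxyphenyl)acrylate | COC(=O)C(=C)c1cc(Br)ccc1OC | intermediate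
8 | methyl (E)-4-acetyl-2-(5-bromo-2-methoxyphenyl)-7-(4-methoxyphenyl)-5-oxohept-6-enoate (racemic diastereomer mixture; not isolated) | COC(=O)C(CC(C(C)=O)C(=O)/C=C/c1ccc(OC)cc1)c1cc(Br)ccc1OC | intermediate
9 | 6-(5-bromo-2-methoxyphenyl)-4-[(E)-3-(4-methoxyphenyl)prop-2-enoyl]cyclohexane-1,3-dione (tautomeric mixture, written as the achiral bis-enol; the keto forms are epimerisable racemates) | O=C(/C=C/c1ccc(OC)cc1)C1=C(O)CC(O)=C(c2cc(Br)ccc2OC)C1 | intermediate
10 | (E)-1-[5-(5-bromo-2-methoxyphenyl)-2,4-dihydroxyphenyl]-3-(4-methoxyphenyl)prop-2-en-1-one | O=C(/C=C/c1ccc(OC)cc1)c1cc(-c2cc(Br)ccc2OC)c(O)cc1O | intermediate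
11 | (E)-1-[5-(5-bromo-2-methoxyphenyl)-2,4-dimethoxyphenyl]-3-(4-methoxyphenyl)prop-2-en-1-one | O=C(/C=C/c1ccc(OC)cc1)c1cc(-c2cc(Br)ccc2OC)c(OC)cc1OC | intermediate
12 | 2,4-dimethoxybenzaldehyde | COc1ccc(C=O)c(OC)c1 | starting material
13 | 1-(2,4-dimethoxyphenyl)prop-2-en-1-ol (racemic) | C=CC(O)c1ccc(OC)cc1OC | intermediate
14 | 1-(2,4-dimethoxyphenyl)prop-2-en-1-one | C=CC(=O)c1ccc(OC)cc1OC | intermediate
15 | (E)-1-(2,4-dimethoxyphenyl)-3-[3-[2,4-dimethoxy-5-[(E)-3-(4-methoxyphenyl)prop-2-enoyl]phenyl]-4-methoxyphenyl]prop-2-en-1-one | COc1ccc(C(=O)/C=C/c2ccc(OC)c(-c3cc(C(=O)/C=C/c4ccc(OC)cc4)c(OC)cc3OC)c2)c(OC)c1 | intermediate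
16 | rhuschalcone VI | O=C(/C=C/c1ccc(O)c(-c2cc(C(=O)/C=C/c3ccc(O)cc3)c(O)cc2O)c1)c1ccc(O)cc1O | target

**Step count and risks**

Total step count: 10. Longest linear sequence: 7 steps (steps 2, 3, 4, 5, 6, 9 and 10, from 4 to 16).

Steps most likely to fail:

1. Step 4.
   - What may go wrong: free alkoxide or the ester enolate may start anionic oligomerisation of the 2-arylacrylate. The Michael adduct may revert or lose its acetyl group by retro-Claisen cleavage before it closes. The methyl ketone enolate may add in a 6-endo sense to the styryl enone instead of attacking the ester. The acidic C3' of the product may add a second acrylate.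
   - Fallback: ring A is bought as an arene and the bond between rings A and C is made by cross-coupling. It sets out from 2 and comes back to the route at 11. Commercial 1-(2,4-dimethoxyphenyl)ethanone (CC(=O)c1ccc(OC)cc1OC) should be iodinated at position 5, para to the 2-methoxy group (N-iodosuccinimide, cat. CF3CO2H, MeCN), to give 1-(5-iodo-2,4-dimethoxyphenyl)ethanone F1. Claisen–Schmidt condensation of this ketone with 2 (KOH, EtOH, rt) should give (E)-1-(5-iodo-2,4-dimethoxyphenyl)-3-(4-methoxyphenyl)prop-2-en-1-one F2. Suzuki–Miyaura coupling with commercial (5-bromo-2-methoxyphenyl)boronic acid (Pd(PPh3)4, Na2CO3, DME/H2O, 60 °C), selective for the C–I bond over the electron-rich C–Br bond, should then give 11.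

2. Step 5.
   - What may go wrong: the quinone may add to the enolised triketone (C–C or C–O bond formation) instead of abstracting hydride. Dehydrogenation may stop short. The oxidant may go on to cyclodehydrogenate the freshly formed 2'-hydroxychalcone towards flavone or aurone.
   - Fallback: ring A is aromatised before any chalcone exists. It sets out from 1 and 7 and comes back to the route at 11. The annulation of step 4 is run with acetylacetone itself (1 in excess, KOtBu, THF/t-BuOH), so that methyl 4-acetyl-2-(5-bromo-2-methoxyphenyl)-5-oxohexanoate F3 forms in the flask and closes to 4-acetyl-6-(5-bromo-2-methoxyphenyl)cyclohexane-1,3-dione F4. This dione is dehydrogenated with catalytic I2 in DMSO at 90 °C, an oxidant that would cyclise a 2'-hydroxychalcone but is harmless to an acetophenone, to give 1-[5-(5-bromo-2-methoxyphenyl)-2,4-dihydroxyphenyl]ethanone F5. Methylation (MeI, K2CO3, DMF) should give 1-[5-(5-bromo-2-methoxyphenyl)-2,4-dimethoxyphenyl]ethanone F6. Claisen–Schmidt condensation with 2 (KOH, EtOH, rt) installs the 4-methoxycinnamoyl unit and gives 11.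

3. Step 9.
   - What may go wrong: the aryl vinyl ketone may polymerise or dimerise at the temperature that the electron-rich aryl bromide needs for oxidative addition. The amine base may add to the vinyl ketone. The chalcone alkene already present may be arylated as well.
   - Fallback: the second enone is built by aldol chemistry instead of a Heck reaction. It sets out from 11 and comes back to the route at 15; steps 7 and 8 are then not needed. Palladium-catalysed reductive carbonylation of 11 (Pd(OAc)2, di(1-adamantyl)-n-butylphosphine, TMEDA, CO/H2 5 bar, toluene, 100 °C) should give 3-[2,4-dimethoxy-5-[(E)-3-(4-methoxyphenyl)prop-2-enoyl]phenyl]-4-methoxybenzaldehyde F7. Its existing ketone has no enolisable hydrogen, so Claisen–Schmidt condensation with commercial 1-(2,4-dimethoxyphenyl)ethanone (KOH, EtOH, rt) can only use the acetophenone as donor and should give 15 with the E geometry.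

Further compounds
F1 | step 4 | 1-(5-iodo-2,4-dimethoxyphenyl)ethanone | CC(=O)c1cc(I)c(OC)cc1OC
F2 | step 4 | (E)-1-(5-iodo-2,4-dimethoxyphenyl)-3-(4-methoxyphenyl)prop-2-en-1-one | O=C(/C=C/c1ccc(OC)cc1)c1cc(I)c(OC)cc1OC
F3 | step 5 | methyl 4-acetyl-2-(5-bromo-2-methoxyphenyl)-5-oxohexanoate | COC(=O)C(CC(C(C)=O)C(C)=O)c1cc(Br)ccc1OC
F4 | step 5 | 4-acetyl-6-(5-bromo-2-methoxyphenyl)cyclohexane-1,3-dione (written as its bis-enol) | CC(=O)C1=C(O)CC(O)=C(c2cc(Br)ccc2OC)C1
F5 | step 5 | 1-[5-(5-bromo-2-methoxyphenyl)-2,4-dihydroxyphenyl]ethanone | CC(=O)c1cc(-c2cc(Br)ccc2OC)c(O)cc1O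
F6 | step 5 | 1-[5-(5-bromo-2-methoxyphenyl)-2,4-dimethoxyphenyl]ethanone | CC(=O)c1cc(-c2cc(Br)ccc2OC)c(OC)cc1OC
F7 | step 9 | 3-[2,4-dimethoxy-5-[(E)-3-(4-methoxyphenyl)prop-2-enoyl]phenyl]-4-methoxybenzaldehyde | O=Cc1ccc(OC)c(-c2cc(C(=O)/C=C/c3ccc(OC)cc3)c(OC)cc2OC)c1
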